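**Strategy.** The route rests on cutting ring B between C4 and C4a and between C1 and C2. The key step exploits two features: C1 is para to the 4'-OH of the pendant ring, hence the methide carbon of a para-quinone methide, and C2 and C4 flank C3, hence with C3 as ketone the α- and α'-carbons of a β-keto ester. In one operation C2 adds to C1 under a chiral phase-transfer catalyst and the C4 enolate then couples with a C4a bromide on palladium, closing ring B and setting C1 and C2. Its precursors are a bromoaryl quinone methide and benzyl 2-(benzyloxy)acetoacetate; C3 is elaborated afterwards.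

Key step: step 5

Assumption: the sense of induction of the phase-transfer catalyst on this substrate pair cannot be predicted with certainty, so the antipode that delivers the (1S,2S) adduct is the one used; 1, 5 and 8 are taken as catalogue compounds.

Step 1
Reactants: 1 2-hydroxy-6-methoxybenzaldehyde
Product: 2 2-(benzyloxy)-6-methoxybenzaldehyde
Conditions: BnBr, K2CO3, DMF, rt
Reagents that add atoms: benzyl bromide, BrCc1ccccc1
Why: Williamson ether synthesis: the phenoxide of 1 should displace bromide from benzyl bromide in an SN2 reaction and no stereocentre is formed.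

Step 2
Reactants: 2 2-(benzyloxy)-6-methoxybenzaldehyde
Product: 4 2-(benzyloxy)-6-methoxyphenol, via aryl formate 3 (not isolated)
Conditions: mCPBA, CH2Cl2, 0 °C to rt; then K2CO3 (cat.), MeOH, rt
Reagents that add atoms: 3-chloroperoxybenzoic acid (mCPBA), OOC(=O)c1cccc(Cl)c1
Why: Baeyer–Villiger (Dakin-type) oxidation: the electron-rich 2,6-dialkoxyaryl group should migrate in the Criegee intermediate to give formate 3, which mild methanolysis cleaves to the phenol while the benzyl ether is untouched.

Step 3
Reactants: 4 2-(benzyloxy)-6-methoxyphenol; 5 5-(benzyloxy)-2-bromo-4-methoxybenzaldehyde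
Product: 7 2-(benzyloxy)-4-{[5-(benzyloxy)-2-bromo-4-methoxyphenyl]methylidene}-6-methoxycyclohexa-2,5-dien-1-one (para-quinone methide; E/Z mixture), via Mannich base 6 (not isolated)
Conditions: piperidine, toluene, reflux (Dean–Stark); then Ac2O, 100 °C
Reagents that add atoms: none
Why: Mannich-type condensation of the para-unsubstituted phenol 4 with the iminium ion of 5 gives Mannich base 6, and loss of piperidine (trapped by acetic anhydride) should give the push–pull stabilised para-quinone methide, the standard preparation of such compounds; the geometry of the exocyclic double bond is irrelevant.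

Step 4
Reactants: 8 benzyl 2-(benzyloxy)acetate
Product: 9 benzyl 2-(benzyloxy)-3-oxobutanoate (racemic)
Conditions: LiHMDS, THF, −78 °C; then MeC(O)N(OMe)Me, −78 to 0 °C; aq. NH4Cl
Reagents that add atoms: N-methoxy-N-methylacetamide, CON(C)C(C)=O
Why: Crossed Claisen-type C-acylation of the lithium enolate of 8 with a Weinreb amide, whose stable tetrahedral adduct should prevent double acylation and release the β-keto ester only on quench; the new stereocentre is labile and is used as the racemate.

Step 5
Reactants: 7 para-quinone methide; 9 benzyl 2-(benzyloxy)-3-oxobutanoate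
Product: 11 benzyl (1S,2S)-2,7-bis(benzyloxy)-1-[3-(benzyloxy)-4-hydroxy-5-methoxyphenyl]-6-methoxy-3-oxo-1,2,3,4-tetrahydronaphthalene-2-carboxylate, via open-chain 1,6-adduct 10 (not isolated)
Conditions: chiral binaphthyl N-spiro quaternary ammonium bromide (2 mol %), Cs2CO3, XPhos Pd G3 (5 mol %), toluene, −20 °C, then 70 °C
Reagents that add atoms: none
Why: Proposed new method: a single-flask relay of two reaction types that are each established but have not been run as one operation on such a substrate, the closest known reactions being the chiral-ion-pair 1,6-conjugate addition of malonates and β-keto esters to para-quinone methides and the Pd-catalysed intramolecular α-arylation of ketone enolates with aryl bromides; both need only carbonate base, so they can share a flask. At −20 °C the chiral ammonium enolate of 9 attacks the methide carbon of 7 through C2, the pendant ring rearomatises to its phenoxide and the C1–C2 bond of 10 is formed; at 70 °C Pd(0) inserts into the C4a–Br bond, the acetyl CH3 of 10 is the only enolisable position because C2 is now quaternary, and C–C reductive elimination forms C4–C4a. Ring B is the one ring closed, six-membered, by reductive elimination from a seven-membered aryl-palladium C-enolate (formally a 6-exo attack of the methyl ketone enolate on C4a). C1 and C2 are both created in the 1,6-addition: the chiral cation blocks one face of the enolate and orients the quinone methide, and the antipode is chosen that gives the (1S,2S) pair, in which after ring closure the C1 aryl group is cis to the C2 benzyloxy group and trans to the ester; the arylation touches no stereocentre. The step needs C- over O-alkylation and 1,6- over 1,2-addition (secured by the aromatisation of the pendant ring), ring closure at C4a and not at C8 (secured by the bromine at C4a) and no retro-1,6-addition or racemisation before the ring is closed (carbonate is the only base and the arylation runs at 70 °C).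

Step 6
Reactants: 11 benzyl (1S,2S)-2,7-bis(benzyloxy)-1-[3-(benzyloxy)-4-hydroxy-5-methoxyphenyl]-6-methoxy-3-oxo-1,2,3,4-tetrahydronaphthalene-2-carboxylate
Product: 12 benzyl (1S,2S)-2,7-bis(benzyloxy)-1-[3-(benzyloxy)-4-hydroxy-5-methoxyphenyl]-6-methoxy-3-methylidene-1,2,3,4-tetrahydronaphthalene-2-carboxylate
Conditions: Zn, CH2Br2, TiCl4, THF/CH2Cl2, 0 °C to rt
Reagents that add atoms: dibromomethane, BrCBr
Why: Takai–Lombardo methylenation: the weakly basic zinc–titanium methylene reagent should olefinate the hindered and readily enolised β-tetralone carbonyl without attacking the benzyl ester or disturbing C1 and C2 (excess reagent covers the free phenol).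

Step 7
Reactants: 12 benzyl (1S,2S)-2,7-bis(benzyloxy)-1-[3-(benzyloxy)-4-hydroxy-5-methoxyphenyl]-6-methoxy-3-methylidene-1,2,3,4-tetrahydronaphthalene-2-carboxylate
Product: 13 benzyl (1S,2S,3R)-2,7-bis(benzyloxy)-1-[3-(benzyloxy)-4-hydroxy-5-methoxyphenyl]-3-hydroxy-3-(hydroxymethyl)-6-methoxy-1,2,3,4-tetrahydronaphthalene-2-carboxylate
Conditions: OsO4 (cat.), NMO, acetone/H2O, rt
Reagents that add atoms: N-methylmorpholine N-oxide, C[N+]1([O-])CCOCC1; water, O
Why: Upjohn dihydroxylation: OsO4 should add to the exocyclic alkene from the ring face opposite the pseudo-axial C1 aryl group and anti to the allylic C2 benzyloxy group (the usual osmylation preference for allylic ethers), which places the C3 oxygen cis to the ester and gives 3R.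

Step 8
Reactants: 13 benzyl (1S,2S,3R)-2,7-bis(benzyloxy)-1-[3-(benzyloxy)-4-hydroxy-5-methoxyphenyl]-3-hydroxy-3-(hydroxymethyl)-6-methoxy-1,2,3,4-tetrahydronaphthalene-2-carboxylate
Product: 14 plicatic acid, (1S,2S,3R)-1-(3,4-dihydroxy-5-methoxyphenyl)-2,3,7-trihydroxy-3-(hydroxymethyl)-6-methoxy-1,2,3,4-tetrahydronaphthalene-2-carboxylic acid
Conditions: H2 (1 atm), Pd(OH)2/C, MeOH/EtOAc, rt
Reagents that add atoms: none
Why: Catalytic hydrogenolysis should cleave the three benzyl ethers and the benzyl ester in one operation under neutral conditions that leave all three stereocentres and the air-sensitive catechol intact.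

**Compound list**

1 | 2-hydroxy-6-methoxybenzaldehyde | COc1cccc(O)c1C=O | starting material
2 | 2-(benzyloxy)-6-methoxybenzaldehyde | COc1cccc(OCc2ccccc2)c1C=O | intermediate
3 | 2-(benzyloxy)-6-methoxyphenyl formate (not isolated) | COc1cccc(OCc2ccccc2)c1OC=O | intermediate
4 | 2-(benzyloxy)-6-methoxyphenol | COc1cccc(OCc2ccccc2)c1O | intermediate
5 | 5-(benzyloxy)-2-bromo-4-methoxybenzaldehyde | COc1cc(Br)c(C=O)cc1OCc1ccccc1 | starting material
6 | 2-(benzyloxy)-4-{[5-(benzyloxy)-2-bromo-4-methoxyphenyl](piperidin-1-yl)methyl}-6-methoxyphenol (Mannich base, racemic, not isolated) | COc1cc(C(N2CCCCC2)c2cc(OCc3ccccc3)c(OC)cc2Br)cc(OCc2ccccc2)c1O | intermediate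
7 | 2-(benzyloxy)-4-{[5-(benzyloxy)-2-bromo-4-methoxyphenyl]methylidene}-6-methoxycyclohexa-2,5-dien-1-one (E/Z mixture) | COC1=CC(=Cc2cc(OCc3ccccc3)c(OC)cc2Br)C=C(OCc2ccccc2)C1=O | intermediate
8 | benzyl 2-(benzyloxy)acetate | O=C(COCc1ccccc1)OCc1ccccc1 | starting material
9 | benzyl 2-(benzyloxy)-3-oxobutanoate (racemic) | CC(=O)C(OCc1ccccc1)C(=O)OCc1ccccc1 | intermediate
10 | benzyl (2S)-2-(benzyloxy)-2-[(S)-[5-(benzyloxy)-2-bromo-4-methoxyphenyl][3-(benzyloxy)-4-hydroxy-5-methoxyphenyl]methyl]-3-oxobutanoate (not isolated) | COc1cc(Br)c(cc1OCc1ccccc1)[C@H](c1cc(OCc3ccccc3)c(O)c(OC)c1)[C@@](OCc1ccccc1)(C(=O)OCc1ccccc1)C(C)=O | intermediate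
11 | benzyl (1S,2S)-2,7-bis(benzyloxy)-1-[3-(benzyloxy)-4-hydroxy-5-methoxyphenyl]-6-methoxy-3-oxo-1,2,3,4-tetrahydronaphthalene-2-carboxylate | COc1cc2c(cc1OCc1ccccc1)[C@H](c1cc(OCc3ccccc3)c(O)c(OC)c1)[C@@](OCc1ccccc1)(C(=O)OCc1ccccc1)C(=O)C2 | intermediate
12 | benzyl (1S,2S)-2,7-bis(benzyloxy)-1-[3-(benzyloxy)-4-hydroxy-5-methoxyphenyl]-6-methoxy-3-methylidene-1,2,3,4-tetrahydronaphthalene-2-carboxylate | COc1cc2c(cc1OCc1ccccc1)[C@H](c1cc(OCc3ccccc3)c(O)c(OC)c1)[C@@](OCc1ccccc1)(C(=O)OCc1ccccc1)C(=C)C2 | intermediate
13 | benzyl (1S,2S,3R)-2,7-bis(benzyloxy)-1-[3-(benzyloxy)-4-hydroxy-5-methoxyphenyl]-3-hydroxy-3-(hydroxymethyl)-6-methoxy-1,2,3,4-tetrahydronaphthalene-2-carboxylate | COc1cc2c(cc1OCc1ccccc1)[C@H](c1cc(OCc3ccccc3)c(O)c(OC)c1)[C@@](OCc1ccccc1)(C(=O)OCc1ccccc1)[C@](O)(CO)C2 | intermediate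
14 | plicatic acid, (1S,2S,3R)-1-(3,4-dihydroxy-5-methoxyphenyl)-2,3,7-trihydroxy-3-(hydroxymethyl)-6-methoxy-1,2,3,4-tetrahydronaphthalene-2-carboxylic acid | COc1cc2c(cc1O)[C@H](c1cc(O)c(O)c(OC)c1)[C@@](O)(C(=O)O)[C@](O)(CO)C2 | target

**Totals.** Total step count: 8. Longest linear sequence: 7 steps (steps 1, 2, 3, 5, 6, 7, 8).

**Steps most likely to fail**

Step 5 (Proposed new method). The ion pair may give weak facial control, so that the wrong relative or absolute configuration at C1/C2 forms. The phenoxide adduct may also lose enantiomeric purity by retro-1,6-addition at the arylation temperature, and the phenoxide or quinone methide may inhibit the palladium catalyst. The fallback sets out from 7 and 9 and separates the two events with known chemistry. A bifunctional cinchona tertiary amine–squaramide (hydrogen-bond catalysis, CH2Cl2, 0 °C, no inorganic base) should add 9 to 7 to give the open-chain adduct 10, which is now isolated. Its phenol is silylated (TBSCl, imidazole, DMF) to the silyl ether F1. A separate Pd-catalysed intramolecular ketone α-arylation (Pd2(dba)3, XPhos, K3PO4, toluene, 80 °C) should then close ring B to the silyl-protected tetralone F2. Fluoride (TBAF, AcOH, THF) brings the sequence back to the route at 11.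

Step 6. Enolisation of the β-tetralone toward C4 and shielding of the carbonyl by the quaternary C2 may stop olefination, and the titanium Lewis acid may ionise benzyl ethers. The fallback sets out from 11. The organocerium reagent from (trimethylsilyl)methyllithium and CeCl3 (THF, −78 °C, one extra equivalent for the phenol) should add to the ketone to give the β-hydroxysilane F3 (both C3 epimers serve). Peterson elimination (aqueous HF, MeCN) comes back to the route at 12.

Step 7. Facial selectivity of the osmylation may be poor, or the electron-rich free phenol may be oxidised under the reoxidant. The fallback sets out from 12 and delivers the C3 oxygen from inside the molecule. Saponification of the benzyl ester (LiOH, THF/MeOH/H2O) should give the acid F4. Iodolactonisation (I2, NaHCO3, MeCN/H2O, 0 °C) should close the iodo-β-lactone F5 by 4-exo attack of the carboxylate on C3, so the C3 oxygen can only arrive on the face of the C2 carboxyl group. Aqueous K2CO3 should open the lactone; the freed C3 alkoxide closes to the spiro-epoxide, and hydroxide opens it at CH2 to give the triol acid F6. Hydrogenolysis under the conditions of step 8 comes back to the route at 14.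

**Further compounds**

F1 | step 5 | benzyl (2S)-2-(benzyloxy)-2-[(S)-[5-(benzyloxy)-2-bromo-4-methoxyphenyl][3-(benzyloxy)-4-[(tert-butyldimethylsilyl)oxy]-5-methoxyphenyl]methyl]-3-oxobutanoate | COc1cc(Br)c(cc1OCc1ccccc1)[C@H](c1cc(OCc3ccccc3)c(O[Si](C)(C)C(C)(C)C)c(OC)c1)[C@@](OCc1ccccc1)(C(=O)OCc1ccccc1)C(C)=O
F2 | step 5 | benzyl (1S,2S)-2,7-bis(benzyloxy)-1-[3-(benzyloxy)-4-[(tert-butyldimethylsilyl)oxy]-5-methoxyphenyl]-6-methoxy-3-oxo-1,2,3,4-tetrahydronaphthalene-2-carboxylate | COc1cc2c(cc1OCc1ccccc1)[C@H](c1cc(OCc3ccccc3)c(O[Si](C)(C)C(C)(C)C)c(OC)c1)[C@@](OCc1ccccc1)(C(=O)OCc1ccccc1)C(=O)C2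
F3 | step 6 | benzyl (1S,2S)-2,7-bis(benzyloxy)-1-[3-(benzyloxy)-4-hydroxy-5-methoxyphenyl]-3-hydroxy-6-methoxy-3-[(trimethylsilyl)methyl]-1,2,3,4-tetrahydronaphthalene-2-carboxylate (C3 epimers) | COc1cc2c(cc1OCc1ccccc1)[C@H](c1cc(OCc3ccccc3)c(O)c(OC)c1)[C@@](OCc1ccccc1)(C(=O)OCc1ccccc1)C(O)(C[Si](C)(C)C)C2
F4 | step 7 | (1S,2S)-2,7-bis(benzyloxy)-1-[3-(benzyloxy)-4-hydroxy-5-methoxyphenyl]-6-methoxy-3-methylidene-1,2,3,4-tetrahydronaphthalene-2-carboxylic acid | COc1cc2c(cc1OCc1ccccc1)[C@H](c1cc(OCc3ccccc3)c(O)c(OC)c1)[C@@](OCc1ccccc1)(C(=O)O)C(=C)C2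
F5 | step 7 | (1S,2S,3S)-2,7-bis(benzyloxy)-1-[3-(benzyloxy)-4-hydroxy-5-methoxyphenyl]-3-(iodomethyl)-6-methoxy-1,2,3,4-tetrahydronaphthalene-2,3-carbolactone (cis-fused β-lactone between the C2 carboxyl group and the C3 oxygen) | COc1cc2c(cc1OCc1ccccc1)[C@H](c1cc(OCc3ccccc3)c(O)c(OC)c1)[C@@]1(OCc3ccccc3)C(=O)O[C@@]1(CI)C2
F6 | step 7 | (1S,2S,3R)-2,7-bis(benzyloxy)-1-[3-(benzyloxy)-4-hydroxy-5-methoxyphenyl]-3-hydroxy-3-(hydroxymethyl)-6-methoxy-1,2,3,4-tetrahydronaphthalene-2-carboxylic acid | COc1cc2c(cc1OCc1ccccc1)[C@H](c1cc(OCc3ccccc3)c(O)c(OC)c1)[C@@](OCc1ccccc1)(C(=O)O)[C@](O)(CO)C2
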